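**Plan**
- Numbering: ring A is the benzo ring (propenal on C1, OMe on C3, ring oxygens O4 and O5); C7' carries the guaiacyl ring B, C8' carries C9'H2OH.
- Cuts: the ring A C1–C7 bond (Heck), then O5–C7' (ring closure), then O4–C8' and C7'–C8' together, leaving a ring A phenol, ethyl diazoacetate and vanillin acetate.
- Enabling feature: C8' of the 1,4-dioxane ring is bonded to O4, C7' and C9', so it can be a carbene carbon that takes up a phenol oxygen and an aldehyde carbon at once, with C9' arriving as the ester.
- Forward: the ring A phenol is made from 5-bromo-o-vanillin; the three-component coupling joins the whole chain; reduction and desilylation follow; the dioxane ring (the only ring formed) closes; the propenal arm comes last.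
- Stereochemistry: C8' is set by the chiral phosphoric acid in the coupling and not touched again; C7' is set under thermodynamic control in the reversible ring closure (trans, hence 7'S); the E alkene comes from the Heck reaction.

Key step: step 3

Assumption: one enantiomer of the phosphoric acid is taken to give the (2R) configuration at the carbene carbon (C8'); whichever delivers it in a trial would be used.

**Route**

Step 1
Reactants: 1 5-bromo-2-hydroxy-3-methoxybenzaldehyde
Product: 3 5-bromo-3-methoxybenzene-1,2-diol, via aryl formate 2 (not isolated)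
Conditions: 30% aq H2O2, 1 M aq NaOH, 0 °C to rt, N2; then aq HCl
Reagents that add atoms: hydrogen peroxide, OO
Why: Dakin oxidation, in which hydroperoxide adds to the ortho-hydroxy aldehyde, the electron-rich aryl group migrates to oxygen, and the formate 2 is saponified in the same flask.

Step 2
Reactants: 3 5-bromo-3-methoxybenzene-1,2-diol
Product: 4 4-bromo-2-methoxy-6-(triisopropylsilyloxy)phenol
Conditions: i-Pr3SiCl (1.05 equiv), imidazole, CH2Cl2/DMF, 0 °C to rt
Reagents that add atoms: chlorotriisopropylsilane, CC(C)[Si](Cl)(C(C)C)C(C)C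
Why: Selective silylation, because only the hydroxyl with a free ortho position is open to the bulky silyl chloride, any silyl transfer between the two catechol oxygens ends on that same less hindered oxygen, and the remaining hydroxyl is too crowded for a second silylation.

Step 3
Reactants: 4 4-bromo-2-methoxy-6-(triisopropylsilyloxy)phenol; 5 ethyl diazoacetate; 6 4-formyl-2-methoxyphenyl acetate (vanillin acetate)
Product: 8 ethyl (2R,3S)-3-(4-acetoxy-3-methoxyphenyl)-2-[4-bromo-2-methoxy-6-(triisopropylsilyloxy)phenoxy]-3-hydroxypropanoate, via oxonium ylide 7 (not isolated)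
Conditions: Rh2(OAc)4 (2 mol %), 3,3'-bis(2,4,6-triisopropylphenyl)-1,1'-binaphthyl-2,2'-diyl hydrogen phosphate (10 mol %) of the appropriate hand for (2R)-8, 6 (1.5 equiv), 4 Å MS, CH2Cl2, 0 °C, 5 (1.2 equiv) added over 4 h by syringe pump
Reagents that add atoms: none
Why: Proposed new method: Rh2(OAc)4 turns 5 into an electrophilic rhodium carbene that the only free hydroxyl of 4 attacks to give the protic oxonium ylide 7 (equivalently its enol), and this nucleophile adds to 6, held and activated by the chiral phosphoric acid through hydrogen bonds, before the formal 1,2-hydrogen shift to the plain O–H insertion product takes place, so that O4–C8' and C7'–C8' form in one operation. The closest known reaction type is the Rh2(OAc)4 and chiral phosphoric acid co-catalysed three-component coupling of aryldiazoacetates, alcohols and aldehydes or imines by aldol- or Mannich-type trapping of oxonium ylides, together with the enantioselective O–H insertion of phenols under the same dual catalysis; new here are the acceptor-only diazo ester, the phenol as ylide donor and the only moderately electrophilic aldehyde. No ring closes. C8' (C2 of 8) is set by the chiral phosphate, which binds the enol hydroxyl through its P=O oxygen and the aldehyde through its P–OH group and so fixes the enol face that is attacked; C7' (C3) follows from the cyclic hydrogen-bonded transition state, expected to favour the syn adduct drawn, but its configuration is of no consequence because it is set again in step 6. The step needs O–H capture to win over arene cyclopropanation, carbonyl ylide formation and carbene dimerisation, and aldol trapping to win over proton transfer; the acidic, electron-rich hydroxyl of 4, the acetyl group that keeps the aldehyde of 6 electrophilic, the excess of 6, the slow addition of 5 and the low temperature are chosen to secure both.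

Step 4
Reactants: 8 ethyl (2R,3S)-3-(4-acetoxy-3-methoxyphenyl)-2-[4-bromo-2-methoxy-6-(triisopropylsilyloxy)phenoxy]-3-hydroxypropanoate
Product: 9 (1S,2S)-2-[4-bromo-2-methoxy-6-(triisopropylsilyloxy)phenoxy]-1-(4-hydroxy-3-methoxyphenyl)propane-1,3-diol
Conditions: LiBH4 (4 equiv), THF/MeOH, 0 °C to rt; aq NH4Cl
Reagents that add atoms: none
Why: Hydride reduction of the α-aryloxy ester to the primary alcohol with reductive cleavage of the aryl acetate in the same flask, a standard ester-to-diol reduction of β-hydroxy-α-aryloxy esters that leaves the aryl bromide, the aryl silyl ether and both stereocentres alone (the C8' descriptor changes from R to S only through the change in substituent priorities).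

Step 5
Reactants: 9 (1S,2S)-2-[4-bromo-2-methoxy-6-(triisopropylsilyloxy)phenoxy]-1-(4-hydroxy-3-methoxyphenyl)propane-1,3-diol
Product: 10 (1S,2S)-2-(4-bromo-2-hydroxy-6-methoxyphenoxy)-1-(4-hydroxy-3-methoxyphenyl)propane-1,3-diol
Conditions: n-Bu4NF (1.1 equiv), AcOH (1.1 equiv), THF, 0 °C
Reagents that add atoms: none
Why: Fluoride-mediated cleavage of the aryl silyl ether, driven by the strong Si–F bond, with acetic acid buffering the phenoxide so that the para-hydroxybenzylic alcohol is not exposed to base.

Step 6
Reactants: 10 (1S,2S)-2-(4-bromo-2-hydroxy-6-methoxyphenoxy)-1-(4-hydroxy-3-methoxyphenyl)propane-1,3-diol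
Product: 11 [(2S,3S)-6-bromo-3-(4-hydroxy-3-methoxyphenyl)-8-methoxy-2,3-dihydro-1,4-benzodioxin-2-yl]methanol (trans, 7'S,8'S)
Conditions: TsOH·H2O (10 mol %), MeCN, 40 °C
Reagents that add atoms: none
Why: Acid-catalysed SN1 etherification, in which the benzylic C7' hydroxyl ionises to a para-hydroxybenzylic cation (a protonated quinone methide) that the ring A hydroxyl O5 captures to close the six-membered dioxane; the closure is reversible, so either C7' epimer of 10 should converge on the diequatorial trans isomer, which is 7'S because C8' is fixed and untouched.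

Step 7
Reactants: 11 [(2S,3S)-6-bromo-3-(4-hydroxy-3-methoxyphenyl)-8-methoxy-2,3-dihydro-1,4-benzodioxin-2-yl]methanol; 12 3,3-diethoxyprop-1-ene (acrolein diethyl acetal)
Product: 14 (7'S,8'S)-nocomtal [(E)-3-{(2S,3S)-3-(4-hydroxy-3-methoxyphenyl)-2-(hydroxymethyl)-8-methoxy-2,3-dihydro-1,4-benzodioxin-6-yl}prop-2-enal], via diethyl acetal 13 (not isolated)
Conditions: Pd(OAc)2 (5 mol %), n-Bu4NOAc, K2CO3, KCl, DMF, 90 °C; then 2 M aq HCl, rt
Reagents that add atoms: water, O
Why: Mizoroki–Heck reaction of the unhindered aryl bromide (oxidative addition to zerovalent palladium formed in situ) with the acrolein acetal under ligand-free, acetate-buffered conditions that direct β-hydride elimination away from the acetal carbon to the E-cinnamaldehyde acetal 13, which dilute acid hydrolyses in the same flask while the thermodynamically preferred trans-dioxane should persist.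

**Compound list**

1 | 5-bromo-2-hydroxy-3-methoxybenzaldehyde | COc1cc(Br)cc(C=O)c1O | starting material
2 | 5-bromo-2-hydroxy-3-methoxyphenyl formate | COc1cc(Br)cc(OC=O)c1O | intermediate
3 | 5-bromo-3-methoxybenzene-1,2-diol | COc1cc(Br)cc(O)c1O | intermediate
4 | 4-bromo-2-methoxy-6-(triisopropylsilyloxy)phenol | COc1cc(Br)cc(O[Si](C(C)C)(C(C)C)C(C)C)c1O | intermediate
5 | ethyl diazoacetate | CCOC(=O)C=[N+]=[N-] | starting material
6 | 4-formyl-2-methoxyphenyl acetate (vanillin acetate) | COc1cc(C=O)ccc1OC(C)=O | starting material
7 | oxonium ylide from 4 and the carbene of 5 (metal-free form) | CCOC(=O)[CH-][OH+]c1c(OC)cc(Br)cc1O[Si](C(C)C)(C(C)C)C(C)C | intermediate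
8 | ethyl (2R,3S)-3-(4-acetoxy-3-methoxyphenyl)-2-[4-bromo-2-methoxy-6-(triisopropylsilyloxy)phenoxy]-3-hydroxypropanoate | COc1cc([C@H](O)[C@@H](Oc2c(OC)cc(Br)cc2O[Si](C(C)C)(C(C)C)C(C)C)C(=O)OCC)ccc1OC(C)=O | intermediate
9 | (1S,2S)-2-[4-bromo-2-methoxy-6-(triisopropylsilyloxy)phenoxy]-1-(4-hydroxy-3-methoxyphenyl)propane-1,3-diol | COc1cc([C@H](O)[C@@H](Oc2c(OC)cc(Br)cc2O[Si](C(C)C)(C(C)C)C(C)C)CO)ccc1O | intermediate
10 | (1S,2S)-2-(4-bromo-2-hydroxy-6-methoxyphenoxy)-1-(4-hydroxy-3-methoxyphenyl)propane-1,3-diol | COc1cc([C@H](O)[C@@H](Oc2c(OC)cc(Br)cc2O)CO)ccc1O | intermediate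
11 | [(2S,3S)-6-bromo-3-(4-hydroxy-3-methoxyphenyl)-8-methoxy-2,3-dihydro-1,4-benzodioxin-2-yl]methanol | COc1cc([C@@H]2Oc3cc(Br)cc(OC)c3O[C@H]2CO)ccc1O | intermediate
12 | 3,3-diethoxyprop-1-ene (acrolein diethyl acetal) | C=CC(OCC)OCC | starting material
13 | [(2S,3S)-6-[(E)-3,3-diethoxyprop-1-en-1-yl]-3-(4-hydroxy-3-methoxyphenyl)-8-methoxy-2,3-dihydro-1,4-benzodioxin-2-yl]methanol | COc1cc([C@@H]2Oc3cc(/C=C/C(OCC)OCC)cc(OC)c3O[C@H]2CO)ccc1O | intermediate
14 | (7'S,8'S)-nocomtal, (E)-3-[(2S,3S)-3-(4-hydroxy-3-methoxyphenyl)-2-(hydroxymethyl)-8-methoxy-2,3-dihydro-1,4-benzodioxin-6-yl]prop-2-enal | COc1cc([C@@H]2Oc3cc(/C=C/C=O)cc(OC)c3O[C@H]2CO)ccc1O | target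

**Summary**

Total step count: 7. Longest linear sequence: 7 steps (1 → 3 → 4 → 8 → 9 → 10 → 11 → 14).

Steps most likely to fail:

1. Step 3 (proposed new method). Proton transfer within the ylide or its enol may outrun C–C bond formation, so that only O–H insertion occurs, or the chiral acid may give poor facial control at C8'. The fallback uses known chemistry, sets out from 4 and 5 and returns to the route at 9.
   - Rh2(OAc)4-catalysed O–H insertion of 5 into 4 in CH2Cl2 without aldehyde should give ethyl 2-[4-bromo-2-methoxy-6-(triisopropylsilyloxy)phenoxy]acetate F1. This is also the material a failed coupling would leave behind, so it can be collected from there.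
   - Mild hydrolysis with Me3SnOH in 1,2-dichloroethane at 70 °C should give 2-[4-bromo-2-methoxy-6-(triisopropylsilyloxy)phenoxy]acetic acid F2.
   - Activation as the pivaloyl mixed anhydride (t-BuCOCl, Et3N, THF, −20 °C) and acylation of (R)-4-benzyloxazolidin-2-one in the presence of LiCl should give (4R)-4-benzyl-3-{2-[4-bromo-2-methoxy-6-(triisopropylsilyloxy)phenoxy]acetyl}-1,3-oxazolidin-2-one F3.
   - Evans syn aldol reaction (n-Bu2BOTf, i-Pr2NEt, CH2Cl2, −78 °C, then 6) should give (4R)-4-benzyl-3-[(2R,3S)-3-(4-acetoxy-3-methoxyphenyl)-2-[4-bromo-2-methoxy-6-(triisopropylsilyloxy)phenoxy]-3-hydroxypropanoyl]-1,3-oxazolidin-2-one F4, with C8' fixed by the auxiliary.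
   - LiBH4 in THF/MeOH then removes auxiliary and acetate together and delivers 9.

2. Step 6. Equilibration may stay incomplete and leave the cis isomer, or the benzylic cation may lose H8' or formaldehyde under acid (enol ether formation), which would erode C8' and the chain. The fallback sets out from 10 and returns at 11, replacing acid ionisation by a kinetically controlled conjugate addition under near-neutral conditions.
   - Me3SiBr in CH2Cl2 at 0 °C should convert the benzylic hydroxyl into the bromide, (2S)-3-bromo-2-(4-bromo-2-hydroxy-6-methoxyphenoxy)-3-(4-hydroxy-3-methoxyphenyl)propan-1-ol F5 (mixture at C3).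
   - Brief shaking with aq NaHCO3 should eliminate HBr to the para-quinone methide, 4-[(2R)-2-(4-bromo-2-hydroxy-6-methoxyphenoxy)-3-hydroxypropylidene]-2-methoxycyclohexa-2,5-dien-1-one F6.
   - The ortho hydroxyl of ring A should then close onto F6 by 6-exo oxa-Michael addition, the mode through which trans-benzodioxanes arise in oxidative phenol couplings, to give 11.

3. Step 7. Oxidative addition into the electron-rich bromide may be slow, β-hydride elimination may go toward the acetal carbon and give the saturated ester, or the phenolic benzyl aryl ether may open under base at 90 °C. The fallback sets out from 11 and returns at 13, and from there to 14 by the same acid hydrolysis. It is a Suzuki–Miyaura coupling of 11 with commercial (E)-2-(3,3-diethoxyprop-1-en-1-yl)-4,4,5,5-tetramethyl-1,3,2-dioxaborolane (Pd(OAc)2, 2-dicyclohexylphosphino-2',6'-dimethoxybiphenyl, K3PO4, THF/H2O, 40 °C). The alkene geometry and position are fixed by the boronate and the temperature is lower. No compound outside the list is made (F0).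

**Further compounds**

F1 | step 3 | ethyl 2-[4-bromo-2-methoxy-6-(triisopropylsilyloxy)phenoxy]acetate | CCOC(=O)COc1c(OC)cc(Br)cc1O[Si](C(C)C)(C(C)C)C(C)C
F2 | step 3 | 2-[4-bromo-2-methoxy-6-(triisopropylsilyloxy)phenoxy]acetic acid | OC(=O)COc1c(OC)cc(Br)cc1O[Si](C(C)C)(C(C)C)C(C)C
F3 | step 3 | (4R)-4-benzyl-3-{2-[4-bromo-2-methoxy-6-(triisopropylsilyloxy)phenoxy]acetyl}-1,3-oxazolidin-2-one | O=C(COc1c(OC)cc(Br)cc1O[Si](C(C)C)(C(C)C)C(C)C)N1[C@H](Cc2ccccc2)COC1=O
F4 | step 3 | (4R)-4-benzyl-3-[(2R,3S)-3-(4-acetoxy-3-methoxyphenyl)-2-[4-bromo-2-methoxy-6-(triisopropylsilyloxy)phenoxy]-3-hydroxypropanoyl]-1,3-oxazolidin-2-one | COc1cc([C@H](O)[C@@H](Oc2c(OC)cc(Br)cc2O[Si](C(C)C)(C(C)C)C(C)C)C(=O)N2[C@H](Cc3ccccc3)COC2=O)ccc1OC(C)=O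
F5 | step 6 | (2S)-3-bromo-2-(4-bromo-2-hydroxy-6-methoxyphenoxy)-3-(4-hydroxy-3-methoxyphenyl)propan-1-ol | COc1cc(C(Br)[C@@H](Oc2c(OC)cc(Br)cc2O)CO)ccc1O
F6 | step 6 | 4-[(2R)-2-(4-bromo-2-hydroxy-6-methoxyphenoxy)-3-hydroxypropylidene]-2-methoxycyclohexa-2,5-dien-1-one | COC1=CC(=C[C@@H](Oc2c(OC)cc(Br)cc2O)CO)C=CC1=O
F0 | step 7 | none | none
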